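The target is cut at its bridging methine, the CH that sits ortho to free OH groups on ring A and ring B and carries the CH2 of the isobutyl chain. Both bonds from that carbon (CH–CH2 and CH–C5 of ring B) are made in one flask. The formyl carbon of a fully substituted ring A aldehyde accepts a 2-methylallyl group from boron, the resulting ortho-hydroxybenzylic borate collapses to an ortho-quinone methide, and the only unsubstituted nuclear carbon of a prenylated phloracetophenone (ring B) adds to it. Both monomers are made without protecting groups from phloracetophenone. Chemoselective hydrogenation of the 1,1-disubstituted alkene finishes the synthesis.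

Key step: step 4

Remark on the chemistry: the bridging CH bears two identical aryl groups, so the target has no stereocentre; borate 8 is formed as a racemate and its stereocentre is lost on ionization. All phenols stay free, because the ortho OH groups drive the key step.

Step 1
Reactants: 1 2,4,6-trihydroxyacetophenone (phloracetophenone, anhydrous)
Product: 3 3-acetyl-2,4,6-trihydroxybenzaldehyde, via aryl iminium chloride 2 (not isolated)
Conditions: POCl3 (1.1 equiv), DMF (1.2 equiv), EtOAc, 0 °C → rt; then H2O, 60 °C
Reagents that add atoms: N,N-dimethylformamide, CN(C)C=O; water, O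
Why: Vilsmeier–Haack formylation: the chloroiminium ion made from DMF and POCl3 attacks one of the two equivalent free nuclear carbons of the electron-rich ring, the iminium group deactivates the ring against a second attack, and aqueous warming hydrolyses 2 to the aldehyde.

Step 2
Reactants: 3 3-acetyl-2,4,6-trihydroxybenzaldehyde; 4 prenyl bromide (1-bromo-3-methylbut-2-ene)
Product: 5 3-acetyl-2,4,6-trihydroxy-5-(3-methylbut-2-enyl)benzaldehyde (ring A monomer)
Conditions: 4 (0.9 equiv), KOH (10% aq, 2.2 equiv), 0 °C; then 1 M HCl to pH 3, 0 °C
Reagents that add atoms: none
Why: C-alkylation of an ambident phloroglucinol polyanion (SN2 at the primary allylic carbon): in water the phenoxide oxygens are solvated, so the one remaining nuclear carbon attacks and tautomerization restores the arene, while a slight deficit of bromide limits geminal double alkylation.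

Step 3
Reactants: 1 2,4,6-trihydroxyacetophenone; 4 prenyl bromide
Product: 6 1-[2,4,6-trihydroxy-3-(3-methylbut-2-enyl)phenyl]ethanone (ring B monomer)
Conditions: 4 (0.8 equiv), KOH (10% aq, 2.2 equiv), 0 °C → rt; then 1 M HCl to pH 3, 0 °C
Reagents that add atoms: none
Why: The same aqueous-base C-prenylation, an established reaction of acylphloroglucinols; the two free nuclear positions are equivalent, so a single mono-prenyl isomer should form, and a deficit of 4 keeps double prenylation low.

Step 4
Reactants: 5 ring A monomer (1 equiv); 6 ring B monomer (2.5 equiv); 7 2-methylallylboronic acid pinacol ester (1.5 equiv)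
Product: 10 4,4-bis[3-acetyl-2,4,6-trihydroxy-5-(3-methylbut-2-enyl)phenyl]-2-methylbut-1-ene, via benzylic pinacol borate 8 (not isolated), via ortho-quinone methide 9 (not isolated)
Conditions: (PhO)2P(O)OH (10 mol %), MeCN/CH2Cl2 (1:1, 0.3 M in 5), 0 → 23 °C, Ar
Reagents that add atoms: none
Why: Proposed new method: the phosphoric acid and the ortho OH of 5 hydrogen-bond a pinacol oxygen of 7, the aldehyde oxygen binds boron, and the 2-methylallyl group passes to the formyl carbon through a six-membered chair transition state to give racemic borate 8 (closest known reaction: Brønsted-acid-catalysed allylboration of aromatic aldehydes such as salicylaldehydes). The B–O oxygen of 8 is benzylic to a ring with three oxygen donors, so proton transfer from an ortho OH expels pinB–OH and leaves ortho-quinone methide 9, whose exocyclic carbon is attacked by C-5 of 6, the one nuclear CH of that ring, before tautomerization returns both rings to arenes (closest known reaction: Friedel–Crafts capture of ortho-quinone methides by acylphloroglucinols). No ring is closed, and no stereocentre remains because the new CH ends up with two identical aryl groups. The step needs aldehyde-over-ketone selectivity, which the higher electrophilicity of the formyl group and the hydrogen-bond chelation of both acetyl groups should provide, and C- over O-capture of 9, which follows because O-adducts revert while the C-adduct rearomatizes. Capture must also outrun the 1,5-hydrogen shift of 9 to a diene, which the excess of 6, the high concentration and the low temperature are meant to secure; the symmetric 2-methylallyl group removes any question of which allyl terminus bonds.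

Step 5
Reactants: 10 4,4-bis[3-acetyl-2,4,6-trihydroxy-5-(3-methylbut-2-enyl)phenyl]-2-methylbut-1-ene
Product: 11 1,1-bis[3-acetyl-2,4,6-trihydroxy-5-(3-methylbut-2-enyl)phenyl]-3-methylbutane (target CNP0215781.0)
Conditions: H2 (1 atm), RhCl(PPh3)3 (5 mol %), PhMe/EtOH (1:1), 23 °C; stopped after one equivalent of H2
Reagents that add atoms: none
Why: Homogeneous hydrogenation with RhCl(PPh3)3, whose rate falls steeply with alkene substitution, so the 1,1-disubstituted alkene should be reduced while the two trisubstituted prenyl alkenes, the aryl ketones and the arenes stay; no stereocentre is created.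

Compound list
1 | 2,4,6-trihydroxyacetophenone (phloracetophenone) | CC(=O)c1c(O)cc(O)cc1O | starting material
2 | N-[(3-acetyl-2,4,6-trihydroxyphenyl)methylidene]-N-methylmethanaminium chloride | CC(=O)c1c(O)cc(O)c(C=[N+](C)C)c1O.[Cl-] | intermediate (not isolated)
3 | 3-acetyl-2,4,6-trihydroxybenzaldehyde | CC(=O)c1c(O)cc(O)c(C=O)c1O | intermediate
4 | prenyl bromide (1-bromo-3-methylbut-2-ene) | CC(C)=CCBr | starting material
5 | 3-acetyl-2,4,6-trihydroxy-5-(3-methylbut-2-enyl)benzaldehyde (ring A monomer) | CC(=O)c1c(O)c(CC=C(C)C)c(O)c(C=O)c1O | intermediate
6 | 1-[2,4,6-trihydroxy-3-(3-methylbut-2-enyl)phenyl]ethanone (ring B monomer) | CC(=O)c1c(O)cc(O)c(CC=C(C)C)c1O | intermediate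
7 | 2-methylallylboronic acid pinacol ester | CC(=C)CB1OC(C)(C)C(C)(C)O1 | starting material
8 | 2-[1-[3-acetyl-2,4,6-trihydroxy-5-(3-methylbut-2-enyl)phenyl]-3-methylbut-3-enyloxy]-4,4,5,5-tetramethyl-1,3,2-dioxaborolane (racemic) | CC(=C)CC(OB1OC(C)(C)C(C)(C)O1)c1c(O)c(CC=C(C)C)c(O)c(C(C)=O)c1O | intermediate (not isolated)
9 | 4-acetyl-3,5-dihydroxy-6-(3-methylbut-3-enylidene)-2-(3-methylbut-2-enyl)cyclohexa-2,4-dien-1-one (exocyclic alkene geometry not defined) | CC(=C)CC=C1C(=O)C(CC=C(C)C)=C(O)C(C(C)=O)=C1O | intermediate (not isolated)
10 | 4,4-bis[3-acetyl-2,4,6-trihydroxy-5-(3-methylbut-2-enyl)phenyl]-2-methylbut-1-ene (no stereocentre) | CC(=C)CC(c1c(O)c(CC=C(C)C)c(O)c(C(C)=O)c1O)c1c(O)c(CC=C(C)C)c(O)c(C(C)=O)c1O | intermediate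
11 | 1,1-bis[3-acetyl-2,4,6-trihydroxy-5-(3-methylbut-2-enyl)phenyl]-3-methylbutane (no stereocentre) | CC(=O)c1c(O)c(CC=C(C)C)c(O)c(C(CC(C)C)c2c(O)c(CC=C(C)C)c(O)c(C(C)=O)c2O)c1O | target

Total step count: 5. Longest linear sequence: 4 steps (steps 1, 2, 4, 5); step 3 supplies ring B in one step.

Steps most likely to fail

Step 4 (new method). Allyl transfer to the strongly hydrogen-bonded, electron-rich formyl group may be too slow. The quinone methide 9 may also tautomerize by 1,5-hydrogen shift before it is arylated, or the acid may close a prenyl or 2-methylallyl group onto a neighbouring phenol. The fallback uses known chemistry and sets out from 6. Two molecules of 6 are joined through 3-methylbutanal (CC(C)CC=O) with catalytic ethylenediammonium diacetate in MeOH/CH2Cl2 at room temperature. Knoevenagel-type condensation should give the ortho-quinone methide 4-acetyl-3,5-dihydroxy-6-(3-methylbutylidene)-2-(3-methylbut-2-enyl)cyclohexa-2,4-dien-1-one F1 (not isolated), and a second molecule of 6 adds to its exocyclic carbon to give the alkylidene-bis(acylphloroglucinol). The fallback comes back to the route at 11 and makes 5, 10 and the hydrogenation unnecessary.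

Step 5. A rhodium hydride may move the terminal double bond into the trisubstituted position, where reduction stalls. Prolonged exposure may begin to reduce the prenyl groups, and the chelating acylphenol units may slow the catalyst. The fallback sets out from 10 and transfers H2 without a metal, from diimide generated from 2-nitrobenzenesulfonohydrazide and Et3N in MeCN at room temperature. The concerted syn transfer cannot isomerize alkenes and favours the less substituted alkene, so the reaction would be run to partial conversion with recycling of 10. It comes back to the route at 11, and no new compound arises on the way (F0).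

Step 2. O-alkylation and geminal double C-alkylation with loss of aromaticity may compete with mono-C-prenylation of the polyanion. The fallback reverses the order of events and sets out from 6. Its single free nuclear carbon is formylated with preformed (chloromethylidene)dimethylammonium chloride in MeCN at −20 → 0 °C, which keeps exposure of the prenyl group to acid short. The iminium salt N-[[3-acetyl-2,4,6-trihydroxy-5-(3-methylbut-2-enyl)phenyl]methylidene]-N-methylmethanaminium chloride F2 (not isolated) is then hydrolysed with aqueous NaOAc. The fallback comes back to the route at 5, and step 1 and compound 3 are then not needed.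

Further compounds
F1 | step 4 | 4-acetyl-3,5-dihydroxy-6-(3-methylbutylidene)-2-(3-methylbut-2-enyl)cyclohexa-2,4-dien-1-one | CC(C)CC=C1C(=O)C(CC=C(C)C)=C(O)C(C(C)=O)=C1O
F0 | step 5 | none | none
F2 | step 2 | N-[[3-acetyl-2,4,6-trihydroxy-5-(3-methylbut-2-enyl)phenyl]methylidene]-N-methylmethanaminium chloride | CC(=O)c1c(O)c(CC=C(C)C)c(O)c(C=[N+](C)C)c1O.[Cl-]
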